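## Analysis of the target

Caraganin C (19) is a 2,3,4-trisubstituted chroman. Ring A is the benzo ring with the 7-methoxy group, and the pyran ring holds O1, C2, C3 and C4. C2 carries a 2,4-dimethoxyphenyl group, C3 a 4-hydroxybenzyl group and C4 an (E)-4-hydroxystyryl group. The SMILES reads as (2R,3R,4R), with H2/H3 and H3/H4 both trans, so all three substituents are equatorial on the half-chair and this should be the most stable diastereomer. The sensitive sites are the two free phenols, the electron-rich styrene (which rules out hydrogenation, strong acid and acid/silane reductions), the O1–C2 bond (a benzylic ether of an ortho,para-dimethoxyaryl ring, easily ionised) and the C4–H bond, which is benzylic and allylic. The hard part is C4: it has no heteroatom and no neighbouring carbonyl in the target, so its absolute configuration must be set in a C–C bond formation and cannot be repaired later. The strategy rests on the exocyclic CH2 at C3, which is benzylic to a para-hydroxyphenyl ring and can therefore be carried as an aryl ketone and deoxygenated late through a para-quinone methide. With that carbonyl drawn in, C4, C3 and C2 are the β-carbon, the α-carbon and the carbinol carbon of an aldol between a ring A chalcone enolate and 2,4-dimethoxybenzaldehyde. The ring A oxygen already sits ortho on the β-aryl group, and the carbonyl makes C3 (enolisation) and C2 (retro-oxa-Michael) correctable after ring closure.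

## Retrosynthetic reasoning

Benzylic C–H and the two O–H bonds (19 from 17 via 18). The last step is planned to change only carbon–heteroatom bonds. The CH2 of the 4-hydroxybenzyl group is traced back to the benzylic acetate 17, and both phenols to triisopropylsilyl ethers. This position is the only one that can pass through a para-quinone methide (18), so hydride can replace oxygen under basic conditions that leave O1–C2, the styrene and C4–H alone. The forward step must free the phenoxide, expel acetate and trap 18 with hydride before it tautomerises.

Carbinol to ketone (17 from 16 from 15). The acetate comes from alcohol 16 and this from the all-trans aryl ketone 15. Nothing is cut; the gain is a carbonyl at the C3 branch, which serves both as the aldol carbonyl and as the handle for stereochemical correction.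

Stereochemical simplification (15 from 14). In 15 the C3 hydrogen is α to the ketone and the O1–C2 bond is β to it. C3 can epimerise through the enolate and C2 through ring opening and reclosure, so 15 is traced back to 14, the same chroman ketone with only C4 defined. The forward step has to be an equilibration that ends in the all-equatorial isomer.

O1–C2 bond (14 from 12 via 13). The pyran ring is opened at the benzylic C2–O bond and not at the aryl O1–C8a bond. C2 ionises readily because of the 2,4-dimethoxyphenyl group, whereas forming the aryl C–O bond would need a metal-catalysed etherification on a crowded secondary alcohol. The cut exposes a β-hydroxy ketone (13, then its methoxymethyl ether 12), which is exactly what an aldol addition delivers. The forward step must unmask the ring A phenol and close the ring without touching C4.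

C2–C3 and C4–vinyl bonds (12 from 5, 9 and 10 via 11). The aldol bond C2–C3 is cut to the enolate 11 and aldehyde 10. The enolate is then cut at the C4–styryl bond, which leaves the plain chalcone 5 and the alkenylborane 9. Cutting the C4–ring A bond instead would require an aryl nucleophile to choose between the 1,4- and 1,6-positions of a dienone, whereas 5 has a single electrophilic carbon. Two skeletal bonds and all three stereocentres are traced to one operation on three fragments of similar size. The forward reaction must deliver the styryl group to one face of 5 under a chiral bisphosphine–rhodium hydroxide catalyst and pass the enolate on to boron without protonation.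

Chalcone (5 from 4, from 2 and 3; 2 from 1). The enone C=C is cut by the Claisen–Schmidt retron to ketone 3 and aldehyde 2, the methoxymethyl ether of 1. The condensation is run on the free phenol (giving 4) and the silyl ether is put on afterwards, because an aryl silyl ether would not survive hydroxide in alcohol.

Alkenylborane (9 from 8, from 7, from 6). The B–C and C–H bonds across the alkene are cut to alkyne 8 (syn hydroboration fixes the E geometry). The alkyne comes from aldehyde 7 by one-carbon homologation and 7 from 6 by silylation.

## Alternatives that were turned down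

Alternative 1: ring closure by hydroalkoxylation of a C2=C3 styrene. The target is traced through its dipivalate A1 to the ring-opened alkene A2, which carries the ring A phenol, a C2=C3 double bond and only the C4 stereocentre. In the forward step acid protonates C3 of the 2,4-dimethoxystyrene unit, and the ring A phenol captures the C2 cation. Because the ionisation is reversible, the all-trans chroman should accumulate. This route is stronger than the chosen one on redox economy: C3 is already at the CH2 level, so no ketone reduction, acylation or deoxygenation is needed and the end-game is one ester cleavage. Against it, C3 is created by protonation and can be corrected only by reopening the ring through the same cation, which means prolonged exposure to acid. That acid also meets the second styrene, whose protonation lets the same phenol close a regioisomeric six-membered ether, and a 1,2-hydride shift followed by loss of H4 would move the double bond into conjugation and erase C4. A2 would also need its own enantioselective construction of C4 next to a trisubstituted alkene, so the early steps are not shorter. The chosen route pays three extra late steps for the ketone but gains a base-mediated correction of C2 and C3 that never exposes the styrenes to strong acid.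

Alternative 2: Danheiser benzannulation to build ring A last. Ring A is cut to the enoyl diazoketone A4 and methoxyacetylene A5. In the forward step, Wolff rearrangement gives a vinylketene that adds A5 by [2+2] cycloaddition, and the cyclobutenone opens (4π) and recloses (6π) to the ring A phenol A3. In its favour, the regiochemistry of the resorcinol-type ring is secure and the phenol emerges free for ring closure. Against it, ring A is the cheapest part of the molecule, and the route needs the whole C2–C3–C4 triad in open-chain form beforehand, with no ring or carbonyl to correct it. In A4 the C4–H is γ to an enone and allylic to the styrene, so it is prone to epimerisation. The Wolff step is photochemical or thermal in the presence of two styrene chromophores (E/Z isomerisation, ketene–alkene cycloaddition), and A5 is volatile and unstable. It is weaker than the chosen route on step count, convergence and stereocontrol; its one advantage, a regiodefined ring A, is obtained in the chosen route from a commercial benzaldehyde.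

Alternative 3: vicinal difunctionalisation of a coumarin. The target is traced to lactone A6, made from 7-methoxycoumarin A7 by copper-catalysed asymmetric conjugate addition of a styrylmagnesium nucleophile at C4 and benzylation of the magnesium enolate at C3. This is stronger than the chosen route on two points: ring A and the pyran ring are bought, and the C3 benzyl group enters at its final oxidation level, trans to C4 by approach anti to the new substituent. Against it, C2 is a lactone carbonyl. The 2,4-dimethoxyphenyl group must be added as an aryl nucleophile (risk of double addition and ring opening) and the resulting lactol deoxygenated. That reduction passes through the C2 oxocarbenium ion under acid/silane conditions, which also threaten the styrene, and it sets C2 kinetically with no means of correction. Asymmetric conjugate addition of alkenyl Grignard reagents to coumarins is also less secure than that of alkyl reagents, and lactone enolates of dihydrocoumarins can expel the phenoxide. The chosen route instead brings in all three substituents in one operation and leaves C2 and C3 under thermodynamic control.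

Key step: step 7

Assumption: the sense of induction is assigned from the usual quadrant model for acyclic (E)-enones, in which the (R)-BINAP–alkenylrhodium intermediate delivers to the αre/βre face of 5; if the first run shows the opposite sense, (S)-BINAP is used with no other change.

## Route

Step 1
Reactants: 1 2-hydroxy-4-methoxybenzaldehyde
Product: 2 4-methoxy-2-(methoxymethoxy)benzaldehyde
Conditions: MOMCl, i-Pr2NEt, CH2Cl2, 0 °C → rt
Reagents that add atoms: chloromethyl methyl ether, COCCl
Why: O-alkylation of the phenol (Williamson-type); the acetal survives the basic condensation and the borane/rhodium step and is later removed by the same acid that ionises C2.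

Step 2
Reactants: 2 4-methoxy-2-(methoxymethoxy)benzaldehyde; 3 4-hydroxyacetophenone
Product: 4 (E)-1-(4-hydroxyphenyl)-3-[4-methoxy-2-(methoxymethoxy)phenyl]prop-2-en-1-one
Conditions: KOH (50 % aq), EtOH, rt → 40 °C; AcOH to pH 6
Reagents that add atoms: none
Why: Claisen–Schmidt condensation with a non-enolisable aldehyde; E1cB dehydration gives the (E)-enone, and the ketone is used as the free phenol because an aryl silyl ether would be cleaved by hydroxide in ethanol.

Step 3
Reactants: 4 (E)-1-(4-hydroxyphenyl)-3-[4-methoxy-2-(methoxymethoxy)phenyl]prop-2-en-1-one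
Product: 5 (E)-3-[4-methoxy-2-(methoxymethoxy)phenyl]-1-[4-(triisopropylsilyloxy)phenyl]prop-2-en-1-one
Conditions: TIPSCl, imidazole, DMF, rt
Reagents that add atoms: chlorotriisopropylsilane, CC(C)[Si](Cl)(C(C)C)C(C)C
Why: Phenol silylation; the triisopropylsilyl ether is chosen over the tert-butyldimethylsilyl ether for its margin in the acidic acetal cleavage of step 8.

Step 4
Reactants: 6 4-hydroxybenzaldehyde
Product: 7 4-(triisopropylsilyloxy)benzaldehyde
Conditions: TIPSCl, imidazole, DMF, rt
Reagents that add atoms: chlorotriisopropylsilane, CC(C)[Si](Cl)(C(C)C)C(C)C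
Why: Phenol silylation under standard conditions.

Step 5
Reactants: 7 4-(triisopropylsilyloxy)benzaldehyde
Product: 8 (4-ethynylphenoxy)triisopropylsilane
Conditions: TMSCHN2, n-BuLi, THF, −78 °C; then 7, −78 °C → rt
Reagents that add atoms: trimethylsilyldiazomethane, C[Si](C)(C)C=[N+]=[N-]
Why: Colvin rearrangement: the lithiated diazo compound adds to the aldehyde, Peterson elimination and loss of N2 give an alkylidene carbene whose 1,2-shift gives the alkyne; the alkoxide-free conditions spare the labile para-formyl aryl silyl ether.

Step 6
Reactants: 8 (4-ethynylphenoxy)triisopropylsilane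
Product: 9 9-{(E)-2-[4-(triisopropylsilyloxy)phenyl]ethenyl}-9-borabicyclo[3.3.1]nonane
Conditions: 9-BBN-H (1.0 equiv) added slowly to 8 (2.0 equiv), THF, 0 °C → rt; excess 8 distilled off (80 °C, 0.01 mbar) and recovered; residue taken up in toluene
Reagents that add atoms: 9-borabicyclo[3.3.1]nonane (used as its dimer), B1C2CCCC1CCC2
Why: Syn, anti-Markovnikov hydroboration gives the (E)-alkenylborane; the excess of alkyne suppresses the second hydroboration to the 1,1-diboryl compound, and it is removed because a terminal alkyne would insert into or protonate the rhodium intermediates of step 7.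

Step 7
Reactants: 5 (E)-3-[4-methoxy-2-(methoxymethoxy)phenyl]-1-[4-(triisopropylsilyloxy)phenyl]prop-2-en-1-one; 9 9-{(E)-2-[4-(triisopropylsilyloxy)phenyl]ethenyl}-9-borabicyclo[3.3.1]nonane; 10 2,4-dimethoxybenzaldehyde
Product: 12 (2S,3S)-3-(2,4-dimethoxyphenyl)-3-hydroxy-2-{(1R,2E)-1-[4-methoxy-2-(methoxymethoxy)phenyl]-3-[4-(triisopropylsilyloxy)phenyl]prop-2-en-1-yl}-1-[4-(triisopropylsilyloxy)phenyl]propan-1-one, via boron enolate 11 (not isolated)
Conditions: [Rh(OH)((R)-BINAP)]2 (2.5 mol %), 9 (1.4 equiv), toluene, 60 °C; then 10, −78 → 0 °C; then MeOH, pH 7 buffer, H2O2 (30 %), 0 °C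
Reagents that add atoms: none
Why: The hydroxo complex transmetalates with 9 to a monovalent alkenylrhodium species, the enone C=C of 5 inserts into the Rh–C bond (C4–vinyl bond) and the oxa-π-allyl rhodium exchanges with a further molecule of 9, which releases the (Z)-boron enolate 11 and regenerates the alkenylrhodium species, so no proton source is needed and the enolate survives. The closest known reaction type is the rhodium–bisphosphine-catalysed 1,4-addition of B-aryl-9-BBN reagents to enones that gives chiral boron enolates for aldol trapping, taken together with the rhodium-catalysed 1,4-addition of alkenylboron reagents. No ring is closed. C4 is set by the ligand: (R)-BINAP is expected to expose the αre/βre face of the (E)-enone, which corresponds to (R) at C4. The enolate is Z because an aryl ketone enolate places oxygen cis to the bulky C4 substituent, and aldehyde 10 then reacts through a chair-like six-membered boron-bridged transition state with its aryl group equatorial, which sets C2 syn to C3. The C3/C4 relationship follows from allylic strain (C4–H in the enolate plane, approach anti to the ortho-substituted ring A aryl group), which predicts the (2S,3S) isomer named here and not the syn isomer whose C2 and C3 map directly onto the target; this selectivity is not needed, since both centres are re-set in step 9. What the step does need is 1,4- over 1,2-addition, transfer of the sp2 alkenyl group and not a cage carbon, face selection at C4, and a catalysed rate above that of the uncatalysed six-centre alkenyl transfer from boron, for which the aprotic medium, the hydroxo precatalyst and the lowest workable temperature are chosen. The oxidative work-up cleaves the boron aldolate, and 12 is passed through deactivated silica and used at once.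

Step 8
Reactants: 12 (2S,3S)-3-(2,4-dimethoxyphenyl)-3-hydroxy-2-{(1R,2E)-1-[4-methoxy-2-(methoxymethoxy)phenyl]-3-[4-(triisopropylsilyloxy)phenyl]prop-2-en-1-yl}-1-[4-(triisopropylsilyloxy)phenyl]propan-1-one
Product: 14 {(4R)-2-(2,4-dimethoxyphenyl)-7-methoxy-4-[(E)-2-(4-triisopropylsilyloxyphenyl)ethenyl]-3,4-dihydro-2H-chromen-3-yl}[4-(triisopropylsilyloxy)phenyl]methanone as a mixture of C2/C3 epimers, via phenol 13 (not isolated)
Conditions: HCl (0.5 M in MeOH), THF, 40 °C; concentrate; CSA (10 mol %), CH2Cl2, 4 Å MS, rt
Reagents that add atoms: none
Why: Acid-catalysed acetal solvolysis frees the ring A phenol, and the 2,4-dimethoxybenzylic carbinol ionises far more readily than the styrene is protonated, so the phenol captures the C2 cation in a 6-exo closure (SN1 etherification) to form O1–C2; C2 and C3 are not controlled here and C4 is untouched.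

Step 9
Reactants: 14 the chroman ketone as a mixture of C2/C3 epimers
Product: 15 {(2R,3R,4R)-2-(2,4-dimethoxyphenyl)-7-methoxy-4-[(E)-2-(4-triisopropylsilyloxyphenyl)ethenyl]-3,4-dihydro-2H-chromen-3-yl}[4-(triisopropylsilyloxy)phenyl]methanone
Conditions: DBU (1 equiv), toluene, 60 °C
Reagents that add atoms: none
Why: Base-mediated equilibration: C3 epimerises through the ketone enolate and C2 through retro-oxa-Michael opening and 6-endo-trig reclosure, so the mixture (and any uncyclised enone phenol) should drain into the isomer with all three substituents equatorial; C4 is not acidic, because in the chroman it is β to the ketone and in the ring-opened enone it sits on the α-carbon, where its anion would be cross-conjugated.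

Step 10
Reactants: 15 the (2R,3R,4R)-chroman ketone
Product: 16 {(2R,4R)-2-(2,4-dimethoxyphenyl)-7-methoxy-4-[(E)-2-(4-triisopropylsilyloxyphenyl)ethenyl]-3,4-dihydro-2H-chromen-3-yl}[4-(triisopropylsilyloxy)phenyl]methanol with C3 as in 15 and the carbinol centre as a mixture
Conditions: NaBH4, CeCl3·7H2O, MeOH–THF, −20 → 0 °C
Reagents that add atoms: none
Why: Luche reduction: fast 1,2-hydride addition in a nearly neutral medium, so the β-aryloxy ketone is reduced before it can ring-open; the new carbinol centre is removed in step 12 and its configuration is irrelevant.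

Step 11
Reactants: 16 the benzylic alcohol
Product: 17 the corresponding benzylic acetate with C2/C3/C4 as in 15 and the acetoxy-bearing centre as a mixture
Conditions: Ac2O, pyridine, DMAP (cat.), CH2Cl2, 0 °C → rt
Reagents that add atoms: acetic anhydride, CC(=O)OC(C)=O
Why: DMAP-catalysed acylation installs the leaving group needed for the 1,6-elimination of step 12.

Step 12
Reactants: 17 the benzylic acetate
Product: 19 caraganin C 4-{[(2R,3R,4R)-2-(2,4-dimethoxyphenyl)-4-[(E)-2-(4-hydroxyphenyl)ethenyl]-7-methoxy-3,4-dihydro-2H-chromen-3-yl]methyl}phenol, via quinone methide 18 (not isolated)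
Conditions: NaBH4 (excess), then Bu4NF (3 equiv), THF–EtOH, 0 °C → rt; aq. NH4Cl
Reagents that add atoms: none
Why: Fluoride cleaves both aryl silyl ethers, the para-phenoxide expels acetate by 1,6-elimination to the para-quinone methide 18, and borohydride, already present, adds hydride to the exocyclic carbon and restores the phenol; only this benzylic position can form a quinone methide, so O1–C2, the styrene and C3 are left alone.

## Compound list

1 | 2-hydroxy-4-methoxybenzaldehyde | COc1ccc(C=O)c(O)c1 | starting material
2 | 4-methoxy-2-(methoxymethoxy)benzaldehyde | COCOc1cc(OC)ccc1C=O | intermediate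
3 | 4-hydroxyacetophenone | CC(=O)c1ccc(O)cc1 | starting material
4 | (E)-1-(4-hydroxyphenyl)-3-[4-methoxy-2-(methoxymethoxy)phenyl]prop-2-en-1-one | O=C(/C=C/c1ccc(OC)cc1OCOC)c1ccc(O)cc1 | intermediate
5 | (E)-3-[4-methoxy-2-(methoxymethoxy)phenyl]-1-[4-(triisopropylsilyloxy)phenyl]prop-2-en-1-one | O=C(/C=C/c1ccc(OC)cc1OCOC)c1ccc(O[Si](C(C)C)(C(C)C)C(C)C)cc1 | intermediate
6 | 4-hydroxybenzaldehyde | O=Cc1ccc(O)cc1 | starting material
7 | 4-(triisopropylsilyloxy)benzaldehyde | O=Cc1ccc(O[Si](C(C)C)(C(C)C)C(C)C)cc1 | intermediate
8 | (4-ethynylphenoxy)triisopropylsilane | C#Cc1ccc(O[Si](C(C)C)(C(C)C)C(C)C)cc1 | intermediate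
9 | 9-{(E)-2-[4-(triisopropylsilyloxy)phenyl]ethenyl}-9-borabicyclo[3.3.1]nonane | CC(C)[Si](C(C)C)(C(C)C)Oc1ccc(/C=C/B2C3CCCC2CCC3)cc1 | intermediate
10 | 2,4-dimethoxybenzaldehyde | COc1ccc(C=O)c(OC)c1 | starting material
11 | 9-{[(1Z,3R,4E)-3-[4-methoxy-2-(methoxymethoxy)phenyl]-1,5-bis[4-(triisopropylsilyloxy)phenyl]penta-1,4-dien-1-yl]oxy}-9-borabicyclo[3.3.1]nonane (boron enolate) | CC(C)[Si](C(C)C)(C(C)C)Oc1ccc(cc1)/C(OB1C2CCCC1CCC2)=C/[C@H](c1ccc(OC)cc1OCOC)/C=C/c1ccc(O[Si](C(C)C)(C(C)C)C(C)C)cc1 | intermediate
12 | (2S,3S)-3-(2,4-dimethoxyphenyl)-3-hydroxy-2-{(1R,2E)-1-[4-methoxy-2-(methoxymethoxy)phenyl]-3-[4-(triisopropylsilyloxy)phenyl]prop-2-en-1-yl}-1-[4-(triisopropylsilyloxy)phenyl]propan-1-one | O[C@H](c1ccc(OC)cc1OC)[C@@H](C(=O)c1ccc(O[Si](C(C)C)(C(C)C)C(C)C)cc1)[C@H](c1ccc(OC)cc1OCOC)/C=C/c1ccc(O[Si](C(C)C)(C(C)C)C(C)C)cc1 | intermediate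
13 | (2S,3S)-3-(2,4-dimethoxyphenyl)-3-hydroxy-2-{(1R,2E)-1-(2-hydroxy-4-methoxyphenyl)-3-[4-(triisopropylsilyloxy)phenyl]prop-2-en-1-yl}-1-[4-(triisopropylsilyloxy)phenyl]propan-1-one | O[C@H](c1ccc(OC)cc1OC)[C@@H](C(=O)c1ccc(O[Si](C(C)C)(C(C)C)C(C)C)cc1)[C@H](c1ccc(OC)cc1O)/C=C/c1ccc(O[Si](C(C)C)(C(C)C)C(C)C)cc1 | intermediate
14 | {(4R)-2-(2,4-dimethoxyphenyl)-7-methoxy-4-[(E)-2-(4-triisopropylsilyloxyphenyl)ethenyl]-3,4-dihydro-2H-chromen-3-yl}[4-(triisopropylsilyloxy)phenyl]methanone, mixture of C2/C3 epimers | COc1ccc2c(c1)OC(c1ccc(OC)cc1OC)C(C(=O)c1ccc(O[Si](C(C)C)(C(C)C)C(C)C)cc1)[C@H]2/C=C/c1ccc(O[Si](C(C)C)(C(C)C)C(C)C)cc1 | intermediate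
15 | {(2R,3R,4R)-2-(2,4-dimethoxyphenyl)-7-methoxy-4-[(E)-2-(4-triisopropylsilyloxyphenyl)ethenyl]-3,4-dihydro-2H-chromen-3-yl}[4-(triisopropylsilyloxy)phenyl]methanone | COc1ccc2c(c1)O[C@@H](c1ccc(OC)cc1OC)[C@H](C(=O)c1ccc(O[Si](C(C)C)(C(C)C)C(C)C)cc1)[C@H]2/C=C/c1ccc(O[Si](C(C)C)(C(C)C)C(C)C)cc1 | intermediate
16 | benzylic alcohol from 15 (ring centres as in 15, carbinol centre as a mixture) | COc1ccc2c(c1)O[C@@H](c1ccc(OC)cc1OC)[C@H](C(O)c1ccc(O[Si](C(C)C)(C(C)C)C(C)C)cc1)[C@H]2/C=C/c1ccc(O[Si](C(C)C)(C(C)C)C(C)C)cc1 | intermediate
17 | benzylic acetate of 16 (ring centres as in 15, acetoxy-bearing centre as a mixture) | COc1ccc2c(c1)O[C@@H](c1ccc(OC)cc1OC)[C@H](C(OC(C)=O)c1ccc(O[Si](C(C)C)(C(C)C)C(C)C)cc1)[C@H]2/C=C/c1ccc(O[Si](C(C)C)(C(C)C)C(C)C)cc1 | intermediate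
18 | para-quinone methide: 4-{[(2R,4R)-2-(2,4-dimethoxyphenyl)-4-[(E)-2-(4-hydroxyphenyl)ethenyl]-7-methoxy-3,4-dihydro-2H-chromen-3-yl]methylidene}cyclohexa-2,5-dien-1-one (ring centres as in 15) | COc1ccc2c(c1)O[C@@H](c1ccc(OC)cc1OC)[C@H](C=C1C=CC(=O)C=C1)[C@H]2/C=C/c1ccc(O)cc1 | intermediate
19 | caraganin C, 4-{[(2R,3R,4R)-2-(2,4-dimethoxyphenyl)-4-[(E)-2-(4-hydroxyphenyl)ethenyl]-7-methoxy-3,4-dihydro-2H-chromen-3-yl]methyl}phenol | COc1ccc2c(c1)O[C@@H](c1ccc(OC)cc1OC)[C@H](Cc1ccc(O)cc1)[C@H]2/C=C/c1ccc(O)cc1 | target

## Step count and least certain steps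

Total step count: 12. Longest linear sequence: 9 steps (steps 1–3 or 4–6, then 7–12).

Step 7 (key step). Three things can go wrong. Insertion of the electron-rich β-aryl enone into the alkenyl–rhodium bond may be slow under a bisphosphine ligand, so that the catalyst decays. The uncatalysed six-centre alkenyl transfer from boron to the s-cis enone may run alongside and erode the enantiomeric purity at C4. The rhodium enolate may be protonated or react with the aldehyde itself instead of being passed on to boron. Poor diastereoselection in the aldol stage is tolerated. The fallback separates the two bond formations. It sets out from 8 and 5 and returns at 11. Alkyne 8 is hydroborated with pinacolborane (Cp2Zr(H)Cl cat.) to the pinacol (E)-alkenylboronate F1, which cannot add without the catalyst. Hayashi–Miyaura addition of F1 to 5 ([Rh(OH)((R)-BINAP)]2, K3PO4 aq, dioxane, 40 °C) gives the (3S)-β-styryl ketone F2. Soft enolisation of F2 with 9-BBN triflate and i-Pr2NEt in CH2Cl2 gives the boron enolate 11, which meets 10 as in step 7.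

Step 12. The quinone methide may tautomerise to the exocyclic alkene (loss of C3), or be captured by fluoride, ethoxide or the liberated phenoxide of a second molecule (oligomerisation) faster than by hydride; the acetate may also be cleaved before it can leave. The fallback avoids the quinone methide. It sets out from 15 and returns at 19. Ketone 15 is condensed with tosylhydrazine (PPTS, EtOH, 60 °C) to the tosylhydrazone F3. Caglioti-type reduction (catecholborane, CHCl3, 0 °C; then sodium acetate trihydrate NaOAc·3H2O, 60 °C) gives caraganin C bis(triisopropylsilyl) ether F4, and Bu4NF in THF releases 19.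

Step 8. The acid may protonate the styrene, after which the freed ring A phenol closes the wrong six-membered ether; silyl ethers may be lost, or the C2 cation may eliminate to the enone without reclosure. The fallback forms O1–C2 by conjugate addition instead of ionisation. It sets out from 12 and returns at 15. Mesylation and elimination (MsCl, Et3N, CH2Cl2, 0 °C; DBU) give the α-(2,4-dimethoxybenzylidene) ketone F5 (C4 as in 12, alkene isomers). Brief acetal cleavage (HCl 0.5 M in MeOH, THF, 40 °C) gives the enone phenol F6, and DBU in toluene closes it by oxa-Michael addition and equilibrates it to 15.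

Step 6. A second hydroboration to the 1,1-diboryl compound may compete, and alkyne carried over would poison the rhodium step. The fallback makes the same borane with fixed stoichiometry. It sets out from 8 and returns at 9. Hydrozirconation and iodination (Cp2Zr(H)Cl, THF; I2) give (E)-[4-(2-iodoethenyl)phenoxy]triisopropylsilane F7. Iodine–lithium exchange (t-BuLi, Et2O, −78 °C) and addition of B-methoxy-9-BBN give the lithium alkenyl(methoxy)borate F8, and BF3·OEt2 strips the methoxide to leave 9; the lithium salts are filtered off in toluene.

Step 9. The equilibration may stop short: ring-opened enone phenol may persist because it is conjugated with the dimethoxyaryl ring, or cis isomers may remain if the energy gap is small. The fallback changes the manifold from anionic to cationic. It sets out from 14 and returns at 15 with no new compound. Catalytic trifluoroacetic acid in CH2Cl2 ionises the O1–C2 bond reversibly to the 2,4-dimethoxybenzylic cation (equilibrating C2), and acid-catalysed enolisation equilibrates C3, so the enolate and retro-oxa-Michael pathway is avoided.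

## Further compounds

F1 | step 7 | (E)-4,4,5,5-tetramethyl-2-{2-[4-(triisopropylsilyloxy)phenyl]ethenyl}-1,3,2-dioxaborolane | CC(C)[Si](C(C)C)(C(C)C)Oc1ccc(/C=C/B2OC(C)(C)C(C)(C)O2)cc1
F2 | step 7 | (3S,4E)-3-[4-methoxy-2-(methoxymethoxy)phenyl]-1,5-bis[4-(triisopropylsilyloxy)phenyl]pent-4-en-1-one | O=C(C[C@H](c1ccc(OC)cc1OCOC)/C=C/c1ccc(O[Si](C(C)C)(C(C)C)C(C)C)cc1)c1ccc(O[Si](C(C)C)(C(C)C)C(C)C)cc1
F3 | step 12 | tosylhydrazone of ketone 15 | COc1ccc2c(c1)O[C@@H](c1ccc(OC)cc1OC)[C@H](C(=NNS(=O)(=O)c1ccc(C)cc1)c1ccc(O[Si](C(C)C)(C(C)C)C(C)C)cc1)[C@H]2/C=C/c1ccc(O[Si](C(C)C)(C(C)C)C(C)C)cc1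
F4 | step 12 | caraganin C bis(triisopropylsilyl) ether | COc1ccc2c(c1)O[C@@H](c1ccc(OC)cc1OC)[C@H](Cc1ccc(O[Si](C(C)C)(C(C)C)C(C)C)cc1)[C@H]2/C=C/c1ccc(O[Si](C(C)C)(C(C)C)C(C)C)cc1
F5 | step 8 | 3-(2,4-dimethoxyphenyl)-2-{(E)-1-[4-methoxy-2-(methoxymethoxy)phenyl]-3-[4-(triisopropylsilyloxy)phenyl]prop-2-en-1-yl}-1-[4-(triisopropylsilyloxy)phenyl]prop-2-en-1-one (C4 as in 12, alkene isomers) | COc1ccc(C=C(C(=O)c2ccc(O[Si](C(C)C)(C(C)C)C(C)C)cc2)[C@H](c2ccc(OC)cc2OCOC)/C=C/c2ccc(O[Si](C(C)C)(C(C)C)C(C)C)cc2)c(OC)c1
F6 | step 8 | 3-(2,4-dimethoxyphenyl)-2-{(E)-1-(2-hydroxy-4-methoxyphenyl)-3-[4-(triisopropylsilyloxy)phenyl]prop-2-en-1-yl}-1-[4-(triisopropylsilyloxy)phenyl]prop-2-en-1-one (C4 as in 12, alkene isomers) | COc1ccc(C=C(C(=O)c2ccc(O[Si](C(C)C)(C(C)C)C(C)C)cc2)[C@H](c2ccc(OC)cc2O)/C=C/c2ccc(O[Si](C(C)C)(C(C)C)C(C)C)cc2)c(OC)c1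
F7 | step 6 | (E)-[4-(2-iodoethenyl)phenoxy]triisopropylsilane | I/C=C/c1ccc(O[Si](C(C)C)(C(C)C)C(C)C)cc1
F8 | step 6 | lithium 9-methoxy-9-{(E)-2-[4-(triisopropylsilyloxy)phenyl]ethenyl}-9-boranuidabicyclo[3.3.1]nonane | CO[B-]1(/C=C/c2ccc(O[Si](C(C)C)(C(C)C)C(C)C)cc2)C3CCCC1CCC3.[Li+]
F0 | step 9 | none | none
A1 | alternative 1 | caraganin C dipivalate | COc1ccc2c(c1)O[C@@H](c1ccc(OC)cc1OC)[C@H](Cc1ccc(OC(=O)C(C)(C)C)cc1)[C@H]2/C=C/c1ccc(OC(=O)C(C)(C)C)cc1
A2 | alternative 1 | ring-opened C2=C3 alkene with free ring A phenol (C4 as in the target, alkene geometry open) | COc1ccc(c(O)c1)[C@H](/C=C/c1ccc(OC(=O)C(C)(C)C)cc1)C(Cc1ccc(OC(=O)C(C)(C)C)cc1)=Cc1ccc(OC)cc1OC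
A3 | alternative 2 | ring A phenol with silylated C2 carbinol (benzannulation product) | CC(C)(C)[Si](C)(C)O[C@@H](c1ccc(OC)cc1OC)[C@H](Cc1ccc(O[Si](C)(C)C(C)(C)C)cc1)[C@H](c1ccc(OC)cc1O)/C=C/c1ccc(O[Si](C)(C)C(C)(C)C)cc1
A4 | alternative 2 | enoyl diazoketone carrying the C2–C3–C4 triad | CC(C)(C)[Si](C)(C)O[C@@H](c1ccc(OC)cc1OC)[C@H](Cc1ccc(O[Si](C)(C)C(C)(C)C)cc1)[C@H](/C=C/C(=O)C=[N+]=[N-])/C=C/c1ccc(O[Si](C)(C)C(C)(C)C)cc1
A5 | alternative 2 | methoxyacetylene | COC#C
A6 | alternative 3 | 3,4-trans-3-(4-silyloxybenzyl)-4-[(E)-4-silyloxystyryl]-7-methoxychroman-2-one | COc1ccc2c(c1)OC(=O)[C@H](Cc1ccc(O[Si](C)(C)C(C)(C)C)cc1)[C@H]2/C=C/c1ccc(O[Si](C)(C)C(C)(C)C)cc1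
A7 | alternative 3 | 7-methoxycoumarin | COc1ccc2ccc(=O)oc2c1
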